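## The problem

The target **29** is (13Z)-2β-acetoxylabda-8(17),13-dien-15-oic acid, (2R,5S,9S,10S). It is a trans-fused decalin (ring A: C1–C5 and C10; ring B: C5–C10) with a gem-dimethyl group at C4, an angular methyl at C10, an exocyclic C8=C17 methylene, and at C9 a five-carbon chain ending in a (Z)-3-methylalk-2-enoic acid. Three of the four stereocentres (C5, C9, C10) are contiguous, and the quaternary C10 is joined through C5 to the quaternary C4, so they are best set in one stereospecific event. The fourth, C2, carries its acetoxy group axially, syn to the C10 methyl and the 4β-methyl. In that orientation it cannot anchor a conformation, but its equatorial 2α-epimer can, so C2 should steer C5/C9/C10 in the epimeric form and be inverted afterwards through the ketone, whose β face is shielded by the two axial methyls. The exocyclic alkene moves into the ring under acid, the (Z)-enoate can lose its geometry by γ-deprotonation, and the acetate survives neither saponification nor hydride or organometallic reagents. The methylene must therefore be made without acid or strong base, the C13=C14 geometry by a stereoretentive bond formation, and the acetate last. The feature that opens the structure is ring B: C6 and C7 are unsubstituted, the bonds C5–C10 and C8–C9 stand 1,4 across the ring, and C9 bears a carbon (C11) that can be an ester. Read backwards, ring B is the adduct of a C5=C6–C7=C8 diene and a C9=C10 enoate, with C1–C4 of ring A as the tether, which is a deca-1,7,9-triene.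

## Retrosynthesis

**C2 and the acid (no skeletal bond cut).** The acetate of **29** is removed first, to hydroxy acid **27**, because it tolerates none of the other late operations; **27** comes from methyl ester **26** by saponification. The axial 2β-alcohol of **26** is traced to ketone **25**, and **25** to the equatorial 2α-alcohol **24** and its silyl ether **23**. A direct SN2 inversion would need a nucleophile to enter along the axial β trajectory between the C10 and 4β methyls. The oxidation–reduction pair asks only that a bulky hydride reach the ketone from the open α face.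

**C8=C17.** The methylene of **23** is cut to the C8 ketone **22**, the ketone to enone **21**, and the enone to the C6=C7 alkene of **20** by allylic oxidation at C8, the only CH2 flanking that alkene. These operations are placed after the side chain for two reasons. A C8 ketone next to a C9 ester would be a β-keto ester, which enolises rather than undergoing methylenation. An exocyclic methylene would also compete with the vinyl group in the hydroboration of the next disconnection. The forward steps must oxidise C8 rather than C5, reduce the enone without touching the enoate, and methylenate without base.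

**C12–C13.** The chain of **20** is cut into alkylborane **19** and methyl (Z)-3-iodobut-2-enoate **18**, which is one step from methyl but-2-ynoate **17**. The neighbouring cut at C11–C12 (propargyl anion on a C11 iodide, then desilylation, carboxylation and syn-carbocupration) needs six operations from the ester and an SN2 reaction at a β-branched, hindered carbon. The B-alkyl Suzuki–Miyaura route needs four and carries the Z geometry over from **18** unchanged. **19** comes from vinyl compound **16**, and **16** from ester **13** through alcohol **14** and aldehyde **15**. The hydroboration must choose the vinyl group over the cis-disubstituted ring alkene, which 9-BBN-H does reliably.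

**C5–C10 and C8–C9 (key).** Cutting both bonds of **13** opens rings A and B at once and gives the acyclic triene **12**, with one stereocentre in place of four. Cutting only one ring (an annulation onto a preformed ring A) would leave the C5/C10 relationship to be solved separately. The forward reaction must be endo-selective (trans fusion), stereospecific in the dienophile (C9/C10), and face-selective under the control of the C2 silyloxy group.

**C1–C2.** Silyl ether **12** comes from alcohol **11**, which is cut between C1 and C2 into dienal **7** and silyl dienolate **10** (from methyl 3-methylbut-2-enoate **8**). This vinylogous aldol cut makes the carbinol centre and the (E)-β-methyl enoate in one step. An acetate aldol followed by ketone olefination would need more steps and would give E/Z mixtures at C9=C10. The forward reaction must be γ-selective and enantioselective on an aliphatic aldehyde.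

**C5=C6 and the chain ends.** Dienal **7** comes from ester **6** by partial reduction. The diene of **6** is cut at C5=C6 into aldehyde **3** and diethyl allylphosphonate **4**, and **3** is the ozonolysis product of methyl 3,3-dimethylpent-4-enoate **1**. All four starting materials (**1**, **4**, **8**, **17**) are commodity chemicals.

## Roads not taken

**Alternative 1:** The cut is C9–C10 together with a contraction of ring A. In the substrate **A1**, C1 bridges C2 and C10 as a cyclopropanol fused to a cyclopentane, and C5 carries a chain ending in an allyl sulfone (C8=C9, sulfonylmethyl C17 on C8).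
- **Forward step:** Mn(pic)3 (manganese tris(picolinate), trivalent manganese) oxidises the cyclopropanol and the C2–C10 bond breaks, leaving the C2 ketone and a tertiary C10 radical in the new six-membered ring A. The radical adds 6-endo to C9 and a sulfonyl radical leaves from C17, giving **A2**.
- **Merits:** **A2** already has the C8=C17 methylene, a C2 carbonyl ready for α-face reduction to the axial alcohol, and an oxygen handle at C12. It would avoid both the C8 oxidation–methylenation sequence and the C2 inversion of the chosen plan, about six steps.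
- **Weak points:** C9 and C10 are set by a radical addition to a trisubstituted alkene, which is not stereospecific, so the 9β configuration depends on a transition-state preference. The enantiopure substrate needs a stereocentre beside a gem-dimethyl group on a cyclopentane plus the cyclopropanol, a longer preparation than that of **12**. The oxidant is stoichiometric.
- **Comparison:** Alternative 1 is better after the ring closure. The chosen plan offers a concerted reaction that fixes all three ring stereocentres by rules (E geometry, endo, equatorial anchor), and a substrate six steps from simple esters.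

**Alternative 2:** The cut is C8–C9 and C11–C12. The substrate **A3** is a preformed ring A carrying a vinyl group (C9=C11) on C10 and a dioxinone joined through C6–C7 to C5.
- **Forward step:** Irradiation gives the intramolecular [2+2] adduct, which closes ring B; K2CO3 in MeOH then opens the four-membered ring between C8 and C12 and delivers **A4**.
- **Merits:** The C8 ketone appears free and is not a β-keto ester, C11–C13 arrive in the same operation, and the 2β-oxygen already has the final configuration. No allylic oxidation or C2 inversion is needed, which is a real advantage over the chosen plan.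
- **Weak points:** The hardest relationship, C5 against the quaternary C10, must be built into ring A beforehand, together with an axial 2β-silyloxy group. The C13 ester then has to become the (Z)-trisubstituted enoate, and olefination of the derived methyl ketone would favour E. The photochemical step is harder to scale.
- **Comparison:** Alternative 2 is better at C8 and C2. The chosen plan makes both rings and three centres from an acyclic triene and fixes 13Z by a stereoretentive coupling.

**Alternative 3:** The cut is C7–C8 and C9–C10, an intermolecular Diels–Alder reaction between the ring A diene **A5** and methyl but-2-ynoate **17**.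
- **Forward step:** AlCl3 or heat gives the cyclohexa-1,4-diene **A6**.
- **Merits:** It is the most convergent route, needs only one stereocentre in the diene, and brings in C17 (as the C8 methyl) and C11 together. In step count to a bicyclic core it beats the chosen plan.
- **Weak points:** The reacting terminus C10 is fully substituted and the vinyl group sits between the C4 gem-dimethyl group and the C10 methyl, so the s-cis conformer is strained and the alkynoate is a sluggish partner. The face of attack at C10 is governed only by the remote C2 substituent. **A6** has no stereocentre at C5 or C9, so the 5α-H, the 9α-H and the exocyclic position of the C8 alkene would all have to come from later reductions and a deconjugation, none of which is reliably selective.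
- **Comparison:** Alternative 3 is shorter but leaves three stereochemical problems open and controls a fourth weakly. The chosen plan settles C5, C9 and C10 in the cycloaddition itself.

Key step: step 7

Remark: ring atoms of all bicyclic intermediates carry labdane numbers, and labdane-type names refer to the normal series (5α-H, 9α-H, 10β-CH3); TBS = tert-butyldimethylsilyl.
Assumption: the (R,R)-bisphosphoramide of step 5 is taken to direct Re-face addition and so give (5R)-**11**; if MTPA-ester analysis shows the opposite sense, the (S,S)-catalyst is used.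

## Route

Step 1
Reactants: 1 methyl 3,3-dimethylpent-4-enoate
Product: 3 methyl 3,3-dimethyl-4-oxobutanoate, via ozonide 2 (not isolated)
Conditions: O3, CH2Cl2, −78 °C; then Me2S, −78 °C to rt
Reagents that add atoms: ozone, [O-][O+]=O
Why: Ozonolysis with reductive work-up; the monosubstituted alkene is the only oxidisable site and the aldehyde formed has no α-hydrogen, so it should be stable to isolation.

Step 2
Reactants: 3 methyl 3,3-dimethyl-4-oxobutanoate; 4 diethyl allylphosphonate
Product: 6 methyl (4E)-3,3-dimethylhepta-4,6-dienoate, via lithiated diethyl allylphosphonate 5 (not isolated)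
Conditions: 4, n-BuLi, THF, −78 °C; then 3, HMPA, −78 °C to rt
Reagents that add atoms: none
Why: Horner–Wadsworth–Emmons-type olefination with the α-lithiated allylphosphonate; HMPA favours α-attack and the elimination, which should give the (E)-terminal diene, and the non-enolisable aldehyde reacts far faster than the ester.

Step 3
Reactants: 6 methyl (4E)-3,3-dimethylhepta-4,6-dienoate
Product: 7 (4E)-3,3-dimethylhepta-4,6-dienal
Conditions: i-Bu2AlH (1.05 equiv), CH2Cl2, −78 °C; aq. KNaC4H4O6
Reagents that add atoms: none
Why: Partial hydride reduction of a methyl ester; the tetrahedral aluminium hemiacetal is stable at −78 °C and releases the aldehyde only on work-up, and the diene is inert.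

Step 4
Reactants: 8 methyl 3-methylbut-2-enoate
Product: 10 (1Z)-1-(tert-butyldimethylsilyloxy)-1-methoxy-3-methylbuta-1,3-diene, via lithium dienolate 9 (not isolated)
Conditions: LiN(i-Pr)2, THF, −78 °C; then t-BuMe2SiCl, DMPU, −78 °C to rt
Reagents that add atoms: tert-butyldimethylsilyl chloride, CC(C)(C)[Si](C)(C)Cl
Why: γ-Deprotonation of the unsaturated ester and O-silylation of the extended enolate (silyl ketene acetal formation); the C1=C2 geometry has no bearing on the next step because the γ-carbon reacts.

Step 5
Reactants: 7 (4E)-3,3-dimethylhepta-4,6-dienal; 10 (1Z)-1-(tert-butyldimethylsilyloxy)-1-methoxy-3-methylbuta-1,3-diene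
Product: 11 methyl (2E,5R,8E)-5-hydroxy-3,7,7-trimethylundeca-2,8,10-trienoate
Conditions: SiCl4 (1.1 equiv), (R,R)-bisphosphoramide [pentane-1,5-diyl-linked bis(N,N'-dimethyl-1,1'-binaphthyl-2,2'-diamine phosphoramide)] (5 mol %), i-Pr2NEt (10 mol %), CH2Cl2, −72 °C; aq. NaHCO3
Reagents that add atoms: none
Why: Enantioselective vinylogous Mukaiyama aldol reaction under Lewis-base-activated SiCl4; the bulky ligated silicon cation shields the α-carbon so the γ-carbon adds and the (E)-enoate results, and the chiral ligand shields one aldehyde face to set the carbinol centre (labdane C2) as R.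

Step 6
Reactants: 11 methyl (2E,5R,8E)-5-hydroxy-3,7,7-trimethylundeca-2,8,10-trienoate
Product: 12 methyl (2E,5R,8E)-5-[(tert-butyldimethylsilyl)oxy]-3,7,7-trimethylundeca-2,8,10-trienoate
Conditions: t-BuMe2SiCl, imidazole, DMF, rt
Reagents that add atoms: tert-butyldimethylsilyl chloride, CC(C)(C)[Si](C)(C)Cl
Why: Standard silylation of a secondary alcohol; the bulky ether serves as the equatorial anchor in the next step and tolerates alkylaluminium chlorides.

Step 7
Reactants: 12 methyl (2E,5R,8E)-5-[(tert-butyldimethylsilyl)oxy]-3,7,7-trimethylundeca-2,8,10-trienoate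
Product: 13 methyl (1S,4aS,7S,8aS)-7-[(tert-butyldimethylsilyl)oxy]-5,5,8a-trimethyl-1,2,4a,5,6,7,8,8a-octahydronaphthalene-1-carboxylate
Conditions: EtAlCl2 (1.1 equiv), CH2Cl2, −20 °C to rt; cold dilute aq. HCl
Reagents that add atoms: none
Why: EtAlCl2 binds the ester carbonyl and lowers the LUMO of the (E)-C9=C10 enoate, and the C5=C6–C7=C8 diene adds to it suprafacially in a concerted, asynchronous intramolecular [4+2] cycloaddition that forms C5–C10 and C8–C9. The closest known reaction type is the Lewis-acid-promoted intramolecular Diels–Alder reaction of (2E,8E)-deca-2,8,10-trienoates to trans-fused octalins, used here with a β-methyl (trisubstituted) dienophile. Ring B closes as the six-membered cycloaddition ring itself; ring A closes as the tether ring when C5–C10 forms, with the C1–C4 tether in a chair. C9 and C10 follow from the E geometry of the dienophile, which places the C10 methyl and C11 cis. C5 follows from the endo orientation of the aluminium-bound ester, which holds the tether anti and gives the trans fusion (5α-H, 10β-CH3). The absolute sense follows from C2: only the chair with the silyloxy group equatorial avoids a 1,3-diaxial clash with the C10 methyl and the axial C4 methyl, so one pair of π-faces reacts. The step thus needs endo and facial selectivity; the Lewis acid secures the first and the stereocentre of 12 the second, while the C4 gem-dimethyl group favours the coiled conformer and raises the rate.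

Step 8
Reactants: 13 methyl (1S,4aS,7S,8aS)-7-[(tert-butyldimethylsilyl)oxy]-5,5,8a-trimethyl-1,2,4a,5,6,7,8,8a-octahydronaphthalene-1-carboxylate
Product: 14 [(1S,4aS,7S,8aS)-7-[(tert-butyldimethylsilyl)oxy]-5,5,8a-trimethyl-1,2,4a,5,6,7,8,8a-octahydronaphthalen-1-yl]methanol
Conditions: LiAlH4, Et2O, 0 °C
Reagents that add atoms: none
Why: Hydride reduction of the hindered ester to the primary alcohol; the ring alkene and the silyl ether are inert.

Step 9
Reactants: 14 [(1S,4aS,7S,8aS)-7-[(tert-butyldimethylsilyl)oxy]-5,5,8a-trimethyl-1,2,4a,5,6,7,8,8a-octahydronaphthalen-1-yl]methanol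
Product: 15 (1S,4aS,7S,8aS)-7-[(tert-butyldimethylsilyl)oxy]-5,5,8a-trimethyl-1,2,4a,5,6,7,8,8a-octahydronaphthalene-1-carbaldehyde
Conditions: Dess–Martin periodinane, NaHCO3, CH2Cl2, 0 °C to rt
Reagents that add atoms: none
Why: Dess–Martin oxidation under buffered, non-epimerising conditions; the 9β-formyl group is also the thermodynamically preferred equatorial epimer.

Step 10
Reactants: 15 (1S,4aS,7S,8aS)-7-[(tert-butyldimethylsilyl)oxy]-5,5,8a-trimethyl-1,2,4a,5,6,7,8,8a-octahydronaphthalene-1-carbaldehyde
Product: 16 tert-butyl{[(2S,4aS,8R,8aR)-8-ethenyl-4,4,8a-trimethyl-1,2,3,4,4a,7,8,8a-octahydronaphthalen-2-yl]oxy}dimethylsilane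
Conditions: Ph3PCH3Br, KOt-Bu, THF, 0 °C to rt
Reagents that add atoms: methyltriphenylphosphonium bromide, C[P+](c1ccccc1)(c1ccccc1)c1ccccc1.[Br-]
Why: Wittig methylenation of an aldehyde, which proceeds even at hindered centres; any epimerisation at C9 would return the favoured equatorial isomer.

Step 11
Reactants: 17 methyl but-2-ynoate
Product: 18 methyl (2Z)-3-iodobut-2-enoate
Conditions: NaI, AcOH, 115 °C
Reagents that add atoms: sodium iodide, [Na+].[I-]
Why: Conjugate hydroiodination of an ynoate; anti addition of HI under these conditions gives the (Z)-β-iodo enoate with iodine cis to the ester.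

Step 12
Reactants: 16 tert-butyl{[(2S,4aS,8R,8aR)-8-ethenyl-4,4,8a-trimethyl-1,2,3,4,4a,7,8,8a-octahydronaphthalen-2-yl]oxy}dimethylsilane; 18 methyl (2Z)-3-iodobut-2-enoate
Product: 20 methyl (13Z)-2α-[(tert-butyldimethylsilyl)oxy]-17-norlabda-6,13-dien-15-oate, via alkylborane 19 (not isolated)
Conditions: 9-BBN-H, THF, 0 °C to rt; then 18, Pd(dppf)Cl2 (5 mol %), AsPh3, aq. Cs2CO3, DMF, rt
Reagents that add atoms: none
Why: Anti-Markovnikov hydroboration of the vinyl group (the cis-disubstituted ring alkene reacts far more slowly) followed by B-alkyl Suzuki–Miyaura coupling; oxidative addition to zerovalent palladium and reductive elimination both retain the alkene geometry, so C12 ends cis to the ester (13Z).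

Step 13
Reactants: 20 methyl (13Z)-2α-[(tert-butyldimethylsilyl)oxy]-17-norlabda-6,13-dien-15-oate
Product: 21 methyl (13Z)-2α-[(tert-butyldimethylsilyl)oxy]-8-oxo-17-norlabda-6,13-dien-15-oate
Conditions: CrO3 (15 equiv), 3,5-dimethylpyrazole (15 equiv), CH2Cl2, −20 °C
Reagents that add atoms: chromium trioxide, O=[Cr](=O)=O
Why: Allylic oxidation of a cyclohexene CH2 to the enone by the CrO3–3,5-dimethylpyrazole complex (hexavalent chromium); C8 is the only allylic CH2 of the ring alkene, C5–H is shielded by two flanking quaternary carbons, and the electron-poor enoate should not be attacked.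

Step 14
Reactants: 21 methyl (13Z)-2α-[(tert-butyldimethylsilyl)oxy]-8-oxo-17-norlabda-6,13-dien-15-oate
Product: 22 methyl (13Z)-2α-[(tert-butyldimethylsilyl)oxy]-8-oxo-17-norlabd-13-en-15-oate
Conditions: [(Ph3P)CuH]6 (0.4 equiv), H2O (3 equiv), toluene, rt
Reagents that add atoms: none
Why: Copper hydride conjugate reduction of the enone; the β,β-disubstituted enoate is far less reactive and the 9β chain stays equatorial.

Step 15
Reactants: 22 methyl (13Z)-2α-[(tert-butyldimethylsilyl)oxy]-8-oxo-17-norlabd-13-en-15-oate
Product: 23 methyl (13Z)-2α-[(tert-butyldimethylsilyl)oxy]labda-8(17),13-dien-15-oate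
Conditions: Zn, CH2Br2, TiCl4, THF (reagent pre-formed), then 22, CH2Cl2, 0 °C to rt; aq. NaHCO3
Reagents that add atoms: dibromomethane, BrCBr
Why: Takai–Lombardo methylenation; the non-basic gem-dimetallic reagent converts the hindered ketone without epimerising C9, attacking the ester or isomerising the (Z)-enoate.

Step 16
Reactants: 23 methyl (13Z)-2α-[(tert-butyldimethylsilyl)oxy]labda-8(17),13-dien-15-oate
Product: 24 methyl (13Z)-2α-hydroxylabda-8(17),13-dien-15-oate
Conditions: Bu4NF, THF, rt to 40 °C
Reagents that add atoms: none
Why: Fluoride-induced cleavage of the silyl ether; no acid is present, so the exocyclic alkene stays in place.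

Step 17
Reactants: 24 methyl (13Z)-2α-hydroxylabda-8(17),13-dien-15-oate
Product: 25 methyl (13Z)-2-oxolabda-8(17),13-dien-15-oate
Conditions: Dess–Martin periodinane, NaHCO3, CH2Cl2, rt
Reagents that add atoms: none
Why: Dess–Martin oxidation of the secondary alcohol; it erases the C2 centre, which has done its work, so that it can be set again.

Step 18
Reactants: 25 methyl (13Z)-2-oxolabda-8(17),13-dien-15-oate
Product: 26 methyl (13Z)-2β-hydroxylabda-8(17),13-dien-15-oate
Conditions: LiBH(s-Bu)3, THF, −78 °C; then NaOH, H2O2, 0 °C
Reagents that add atoms: none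
Why: Diastereoselective ketone reduction; the β face of C2 is blocked by the syn-axial C10 and 4β methyl groups, so the bulky hydride enters from the α face and the axial 2β-alcohol results, while the hindered enoate is not reduced at −78 °C.

Step 19
Reactants: 26 methyl (13Z)-2β-hydroxylabda-8(17),13-dien-15-oate
Product: 27 (13Z)-2β-hydroxylabda-8(17),13-dien-15-oic acid
Conditions: LiOH, THF/MeOH/H2O, 40 °C; then cold dilute aq. HCl to pH 3
Reagents that add atoms: lithium hydroxide, [Li+].[OH-]
Why: Saponification of the methyl ester by acyl–oxygen cleavage; hydroxide does not deprotonate the γ-position, so the Z geometry should be kept.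

Step 20
Reactants: 27 (13Z)-2β-hydroxylabda-8(17),13-dien-15-oic acid
Product: 29 (13Z)-2β-acetoxylabda-8(17),13-dien-15-oic acid, via mixed anhydride 28 (not isolated)
Conditions: Ac2O, pyridine, DMAP, CH2Cl2, rt to 40 °C; then aq. NaHCO3/THF, rt, and acidification to pH 3
Reagents that add atoms: acetic anhydride, CC(=O)OC(C)=O
Why: DMAP-catalysed acetylation of the hindered axial alcohol; the acid is converted in passing into the mixed anhydride, which is hydrolysed on aqueous work-up while the secondary acetate remains.

## Compound list

1 | methyl 3,3-dimethylpent-4-enoate | COC(=O)CC(C)(C)C=C | starting material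
2 | methyl 3-methyl-3-(1,2,4-trioxolan-3-yl)butanoate (ozonide, racemic) | COC(=O)CC(C)(C)C1OCOO1 | intermediate
3 | methyl 3,3-dimethyl-4-oxobutanoate | COC(=O)CC(C)(C)C=O | intermediate
4 | diethyl allylphosphonate | C=CCP(=O)(OCC)OCC | starting material
5 | lithiated diethyl allylphosphonate (α-lithio) | [Li+].C=C[CH-]P(=O)(OCC)OCC | intermediate
6 | methyl (4E)-3,3-dimethylhepta-4,6-dienoate | COC(=O)CC(C)(C)/C=C/C=C | intermediate
7 | (4E)-3,3-dimethylhepta-4,6-dienal | O=CCC(C)(C)/C=C/C=C | intermediate
8 | methyl 3-methylbut-2-enoate | COC(=O)C=C(C)C | starting material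
9 | lithium dienolate of 8 (O–Li cis to C3) | [Li+].CO/C([O-])=C/C(C)=C | intermediate
10 | (1Z)-1-(tert-butyldimethylsilyloxy)-1-methoxy-3-methylbuta-1,3-diene | CO/C(O[Si](C)(C)C(C)(C)C)=C/C(C)=C | intermediate
11 | methyl (2E,5R,8E)-5-hydroxy-3,7,7-trimethylundeca-2,8,10-trienoate | COC(=O)/C=C(\C)C[C@@H](O)CC(C)(C)/C=C/C=C | intermediate
12 | methyl (2E,5R,8E)-5-[(tert-butyldimethylsilyl)oxy]-3,7,7-trimethylundeca-2,8,10-trienoate | COC(=O)/C=C(\C)C[C@@H](O[Si](C)(C)C(C)(C)C)CC(C)(C)/C=C/C=C | intermediate
13 | methyl (1S,4aS,7S,8aS)-7-[(tert-butyldimethylsilyl)oxy]-5,5,8a-trimethyl-1,2,4a,5,6,7,8,8a-octahydronaphthalene-1-carboxylate (trans-fused; 2α-OTBS, 5α-H, 10β-CH3, 9β-CO2CH3, C6=C7) | C1C=C[C@H]2C(C)(C)C[C@H](O[Si](C)(C)C(C)(C)C)C[C@]2(C)[C@H]1C(=O)OC | intermediate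
14 | [(1S,4aS,7S,8aS)-7-[(tert-butyldimethylsilyl)oxy]-5,5,8a-trimethyl-1,2,4a,5,6,7,8,8a-octahydronaphthalen-1-yl]methanol | C1C=C[C@H]2C(C)(C)C[C@H](O[Si](C)(C)C(C)(C)C)C[C@]2(C)[C@H]1CO | intermediate
15 | (1S,4aS,7S,8aS)-7-[(tert-butyldimethylsilyl)oxy]-5,5,8a-trimethyl-1,2,4a,5,6,7,8,8a-octahydronaphthalene-1-carbaldehyde | C1C=C[C@H]2C(C)(C)C[C@H](O[Si](C)(C)C(C)(C)C)C[C@]2(C)[C@H]1C=O | intermediate
16 | tert-butyl{[(2S,4aS,8R,8aR)-8-ethenyl-4,4,8a-trimethyl-1,2,3,4,4a,7,8,8a-octahydronaphthalen-2-yl]oxy}dimethylsilane (9β-vinyl, 2α-OTBS, C6=C7) | C1C=C[C@H]2C(C)(C)C[C@H](O[Si](C)(C)C(C)(C)C)C[C@]2(C)[C@H]1C=C | intermediate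
17 | methyl but-2-ynoate | CC#CC(=O)OC | starting material
18 | methyl (2Z)-3-iodobut-2-enoate | COC(=O)/C=C(/C)I | intermediate
19 | 9-alkyl-9-borabicyclo[3.3.1]nonane from 16 (boron on C12; ring stereocentres as in 16) | C1C=C[C@H]2C(C)(C)C[C@H](O[Si](C)(C)C(C)(C)C)C[C@]2(C)[C@H]1CCB1C2CCCC1CCC2 | intermediate
20 | methyl (13Z)-2α-[(tert-butyldimethylsilyl)oxy]-17-norlabda-6,13-dien-15-oate | C1C=C[C@H]2C(C)(C)C[C@H](O[Si](C)(C)C(C)(C)C)C[C@]2(C)[C@H]1CC/C(C)=C\C(=O)OC | intermediate
21 | methyl (13Z)-2α-[(tert-butyldimethylsilyl)oxy]-8-oxo-17-norlabda-6,13-dien-15-oate | O=C1C=C[C@H]2C(C)(C)C[C@H](O[Si](C)(C)C(C)(C)C)C[C@]2(C)[C@H]1CC/C(C)=C\C(=O)OC | intermediate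
22 | methyl (13Z)-2α-[(tert-butyldimethylsilyl)oxy]-8-oxo-17-norlabd-13-en-15-oate | O=C1CC[C@H]2C(C)(C)C[C@H](O[Si](C)(C)C(C)(C)C)C[C@]2(C)[C@H]1CC/C(C)=C\C(=O)OC | intermediate
23 | methyl (13Z)-2α-[(tert-butyldimethylsilyl)oxy]labda-8(17),13-dien-15-oate | C=C1CC[C@H]2C(C)(C)C[C@H](O[Si](C)(C)C(C)(C)C)C[C@]2(C)[C@H]1CC/C(C)=C\C(=O)OC | intermediate
24 | methyl (13Z)-2α-hydroxylabda-8(17),13-dien-15-oate | C=C1CC[C@H]2C(C)(C)C[C@H](O)C[C@]2(C)[C@H]1CC/C(C)=C\C(=O)OC | intermediate
25 | methyl (13Z)-2-oxolabda-8(17),13-dien-15-oate | C=C1CC[C@H]2C(C)(C)CC(=O)C[C@]2(C)[C@H]1CC/C(C)=C\C(=O)OC | intermediate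
26 | methyl (13Z)-2β-hydroxylabda-8(17),13-dien-15-oate | C=C1CC[C@H]2C(C)(C)C[C@@H](O)C[C@]2(C)[C@H]1CC/C(C)=C\C(=O)OC | intermediate
27 | (13Z)-2β-hydroxylabda-8(17),13-dien-15-oic acid | C=C1CC[C@H]2C(C)(C)C[C@@H](O)C[C@]2(C)[C@H]1CC/C(C)=C\C(=O)O | intermediate
28 | acetic (13Z)-2β-acetoxylabda-8(17),13-dien-15-oic anhydride | C=C1CC[C@H]2C(C)(C)C[C@@H](OC(C)=O)C[C@]2(C)[C@H]1CC/C(C)=C\C(=O)OC(C)=O | intermediate
29 | (13Z)-2β-acetoxylabda-8(17),13-dien-15-oic acid, (2R,5S,9S,10S) | C=C1CC[C@H]2C(C)(C)C[C@@H](OC(C)=O)C[C@]2(C)[C@H]1CC/C(C)=C\C(=O)O | target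

## Step count and risks

Total step count: 20 (steps 4 and 11 prepare the dienolate **10** and the iodoenoate **18**).
Longest linear sequence: 18 steps from **1** (steps 1–3, 5–10, 12–20).

**Step 7 (key).** The cycloaddition may be slow, because the dienophile is trisubstituted and the C5–C10 bond joins a carbon next to quaternary C4 to a carbon that becomes quaternary. Prolonged exposure to the Lewis acid could then lead to cationic oligomerisation of the diene, erosion of the endo preference, or loss of the silyl ether. The fallback changes the activating group. It sets out from **12**: reduction with i-Bu2AlH gives the allylic alcohol (2E,5R,8E)-5-[(tert-butyldimethylsilyl)oxy]-3,7,7-trimethylundeca-2,8,10-trien-1-ol F1, and MnO2 gives the enal (2E,5R,8E)-5-[(tert-butyldimethylsilyl)oxy]-3,7,7-trimethylundeca-2,8,10-trienal F2. The far more electrophilic enal should cyclise with Me2AlCl at −78 to −20 °C through the same endo, equatorial-anchor transition state. This returns to the route at aldehyde **15** and makes steps 8 and 9 unnecessary.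

**Step 13.** Hydrogen abstraction at the tertiary C5–H, followed by allylic transposition, would put the carbonyl at C7; the γ-positions of the side-chain enoate could also be oxidised. The fallback uses an ene–[2,3] mechanism, which prefers an allylic CH2 over a CH and returns the alkene to its place. From **20**, SeO2 (catalytic) with t-BuOOH in CH2Cl2 should give the allylic alcohol methyl (13Z)-2α-[(tert-butyldimethylsilyl)oxy]-8α-hydroxy-17-norlabda-6,13-dien-15-oate F3 (either C8 epimer serves). Dess–Martin oxidation then returns to the route at **21**.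

**Step 5.** The β-quaternary aliphatic aldehyde may react slowly, and enantioselectivity or γ-selectivity may fall short. The fallback builds the same unit from an alkyne. From **7**, a chiral BINOL-phosphoric-acid-catalysed propargylation with allenylboronic acid pinacol ester gives (4R,7E)-6,6-dimethyldeca-7,9-dien-1-yn-4-ol F4. Zr-catalysed methylalumination (AlMe3, Cp2ZrCl2), which adds methyl and aluminium syn, followed by a ClCO2Me quench returns to the route at **11** with the E geometry fixed by the mechanism.

**Step 15.** Methylenation of the hindered C8 ketone may stall, or enolisation towards C9 may compete. The fallback is a two-stage Peterson olefination. From **22**, Me3SiCH2MgCl with CeCl3 at −78 °C adds to the ketone in preference to the hindered enoate and gives the β-hydroxysilane methyl (13Z)-2α-[(tert-butyldimethylsilyl)oxy]-8β-hydroxy-8α-[(trimethylsilyl)methyl]-17-norlabd-13-en-15-oate F5 (either C8 epimer serves). Aqueous HF in MeCN then causes elimination and removes the silyl ether in the same operation, returning to the route at **24**.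

**Step 20.** Acetylation of the axial alcohol between two syn-axial methyls may be incomplete, and forcing it in the presence of the free acid invites side reactions of the mixed anhydride. The fallback reverses the order of the last two operations. From **26**, Ac2O with DMAP in pyridine at 60 °C gives methyl (13Z)-2β-acetoxylabda-8(17),13-dien-15-oate F6. LiI in refluxing EtOAc then cleaves the methyl ester by SN2 attack at the methyl group, which leaves the secondary acetate untouched, and acidification gives **29**.

## Further compounds

F1 | step 7 | (2E,5R,8E)-5-[(tert-butyldimethylsilyl)oxy]-3,7,7-trimethylundeca-2,8,10-trien-1-ol | OC/C=C(\C)C[C@@H](O[Si](C)(C)C(C)(C)C)CC(C)(C)/C=C/C=C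
F2 | step 7 | (2E,5R,8E)-5-[(tert-butyldimethylsilyl)oxy]-3,7,7-trimethylundeca-2,8,10-trienal | O=C/C=C(\C)C[C@@H](O[Si](C)(C)C(C)(C)C)CC(C)(C)/C=C/C=C
F3 | step 13 | methyl (13Z)-2α-[(tert-butyldimethylsilyl)oxy]-8α-hydroxy-17-norlabda-6,13-dien-15-oate | O[C@@H]1C=C[C@H]2C(C)(C)C[C@H](O[Si](C)(C)C(C)(C)C)C[C@]2(C)[C@H]1CC/C(C)=C\C(=O)OC
F4 | step 5 | (4R,7E)-6,6-dimethyldeca-7,9-dien-1-yn-4-ol | C#CC[C@@H](O)CC(C)(C)/C=C/C=C
F5 | step 15 | methyl (13Z)-2α-[(tert-butyldimethylsilyl)oxy]-8β-hydroxy-8α-[(trimethylsilyl)methyl]-17-norlabd-13-en-15-oate | C[Si](C)(C)C[C@]1(O)CC[C@H]2C(C)(C)C[C@H](O[Si](C)(C)C(C)(C)C)C[C@]2(C)[C@H]1CC/C(C)=C\C(=O)OC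
F6 | step 20 | methyl (13Z)-2β-acetoxylabda-8(17),13-dien-15-oate | C=C1CC[C@H]2C(C)(C)C[C@@H](OC(C)=O)C[C@]2(C)[C@H]1CC/C(C)=C\C(=O)OC
A1 | alternative 1 | 4-[(3E)-6-(tert-butyldimethylsilyloxy)-3-(phenylsulfonylmethyl)hex-3-en-1-yl]-3,3,5-trimethylbicyclo[3.1.0]hexan-1-ol (cyclopropane anti to the chain; the configuration at the cyclopropane carbons is lost on ring opening) | CC(C)(C)[Si](C)(C)OCC/C=C(/CS(=O)(=O)c1ccccc1)CC[C@H]2C(C)(C)C[C@]3(O)C[C@]23C
A2 | alternative 1 | 12-(tert-butyldimethylsilyloxy)-13,14,15,16-tetranorlabd-8(17)-en-2-one | C=C1CC[C@H]2C(C)(C)CC(=O)C[C@]2(C)[C@H]1CCO[Si](C)(C)C(C)(C)C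
A3 | alternative 2 | 2,2-dimethyl-6-{2-[ring A: 2β-(tert-butyldimethylsilyloxy)-4,4,10β-trimethyl-10α-vinylcyclohexan-5β-yl]ethyl}-4H-1,3-dioxin-4-one | CC1(C)OC(=O)C=C(CC[C@H]2C(C)(C)C[C@@H](O[Si](C)(C)C(C)(C)C)C[C@]2(C)C=C)O1
A4 | alternative 2 | methyl 2β-(tert-butyldimethylsilyloxy)-8-oxo-14,15,16,17-tetranorlabdan-13-oate | O=C1CC[C@H]2C(C)(C)C[C@@H](O[Si](C)(C)C(C)(C)C)C[C@]2(C)[C@H]1CCC(=O)OC
A5 | alternative 3 | tert-butyl{[(1R)-4-ethenyl-3,5,5-trimethylcyclohex-3-en-1-yl]oxy}dimethylsilane | C=CC1=C(C)C[C@@H](O[Si](C)(C)C(C)(C)C)CC1(C)C
A6 | alternative 3 | methyl 2α-(tert-butyldimethylsilyloxy)drima-5,8-dien-11-oate (10β-methyl) | CC1CC=C2C(C)(C)C[C@H](O[Si](C)(C)C(C)(C)C)C[C@]2(C)C=1C(=O)OC
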